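**Retrosynthetic overview**

1. Feature: the ring is numbered C1 (ketone), C2 (CH2OH), C3 (=CH), C4 (quaternary), C5 (enol-ester arm), C6 (acetonyl), C7 (CH2). C7 is the only enolisable carbon beside the C1 enone, because C2 is sp2 and C4 has no hydrogen. C6 is β to the acetonyl carbonyl, so tying that carbonyl to the one-carbon arm on C5 as a 5-substituted 5,6-dihydropyran-2-one makes C6 a Michael acceptor held next to C5.
2. Key disconnection C6–C7: a C7 β-keto allyl ester carbanion adds 7-exo-trig to the lactone β-carbon. This closes the seven-membered ring cis-fused to the lactone and relays C5 to C6.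
3. After closure: lactone to Weinreb amide; C5 arm CH2OH → CHO → C≡CH; MeMgBr; deallylative decarboxylation; ruthenium-catalysed addition of 3-methylbut-2-enoic acid (Z-enol ester); desilylation.
4. Before closure: C5 from rhodium/BINAP vinylation of furan-2(5H)-one, the vinyl group being cut to an acetal before the homoprenyl alkene exists; C4 by homoprenylation then methylation of the lactone enolate; the Z-enone by trans-hydrostannation/iodination, formylation and acetate aldol; the dihydropyranone by Z-olefination of the C6 aldehyde and lactonisation, with C1 oxidised last.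
5. Ring order: γ-butyrolactone template (opened in step 7) → dihydropyranone (step 14) → cycloheptenone (step 16) → lactone opened (step 17).

Key step: step 16

Remark on the chemistry: the facial sense of the rhodium/BINAP vinylation of furan-2(5H)-one is assumed to follow that of cyclic enones and six-membered unsaturated lactones, which calls for (R)-BINAP; if the opposite sense is found, (S)-BINAP is used and nothing else changes. The C2 hydroxymethyl group is carried as its tert-butyldiphenylsilyl ether so that it survives the aqueous acid of step 13. The target ring numbering C1–C7 is used for all intermediates.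

**Route**

Step 1
Reactants: 1 furan-2(5H)-one; 2 potassium vinyltrifluoroborate
Product: 3 (R)-4-vinyldihydrofuran-2(3H)-one
Conditions: [RhCl(C8H12)]2 (2.5 mol %), (R)-BINAP (5.5 mol %), Et3N, dioxane/H2O (10:1), 80 °C
Reagents that add atoms: none
Why: Rhodium-catalysed asymmetric conjugate addition of an alkenylboron reagent to a cyclic unsaturated lactone, in which the vinylrhodium–BINAP species should add to one enantiotopic face of the butenolide and so set C5.

Step 2
Reactants: 3 (R)-4-vinyldihydrofuran-2(3H)-one
Product: 5 (S)-4-(dimethoxymethyl)dihydrofuran-2(3H)-one, via aldehyde 4 (not isolated)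
Conditions: O3, CH2Cl2/MeOH, −78 °C; Me2S, −78 °C → rt; then HC(OMe)3, p-TsOH·H2O (cat.), rt
Reagents that add atoms: ozone, [O-][O+]=O (carbonyl oxygen of 4); trimethyl orthoformate, COC(OC)OC
Why: Ozonolysis with reductive work-up followed by acid-catalysed acetalisation in the same flask is done here because the vinyl group is still the only alkene, and the epimerisable α-branched aldehyde is trapped as its acetal without isolation, so C5 should stay intact (its descriptor changes only through the priority rules).

Step 3
Reactants: 6 5-bromo-2-methylpent-2-ene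
Product: 7 5-iodo-2-methylpent-2-ene
Conditions: NaI, acetone, reflux
Reagents that add atoms: sodium iodide, [Na+].[I-]
Why: Finkelstein halide exchange, driven by precipitation of NaBr, should give the primary iodide that a lactone enolate alkylates cleanly.

Step 4
Reactants: 5 (S)-4-(dimethoxymethyl)dihydrofuran-2(3H)-one; 7 5-iodo-2-methylpent-2-ene
Product: 8 (3S,4S)-4-(dimethoxymethyl)-3-(4-methylpent-3-en-1-yl)dihydrofuran-2(3H)-one
Conditions: LiN(i-Pr)2, THF, −78 °C; then 7, DMPU, −78 → −30 °C
Reagents that add atoms: none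
Why: Lactone enolate alkylation (SN2) with a primary iodide should occur anti to the acetal-bearing carbon, although the configuration of this new centre is immaterial because it is re-enolised in step 5.

Step 5
Reactants: 8 (3S,4S)-4-(dimethoxymethyl)-3-(4-methylpent-3-en-1-yl)dihydrofuran-2(3H)-one
Product: 9 (3R,4S)-4-(dimethoxymethyl)-3-methyl-3-(4-methylpent-3-en-1-yl)dihydrofuran-2(3H)-one
Conditions: LiN(i-Pr)2, THF, −78 °C; MeI, −78 → −40 °C
Reagents that add atoms: iodomethane, CI
Why: In this second enolate alkylation allylic 1,2-strain should turn the acetal substituent pseudo-axial, so the small electrophile enters anti to it; methyl ends trans and homoprenyl cis to the acetal carbon, which is the quaternary C4 of the target.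

Step 6
Reactants: 9 (3R,4S)-4-(dimethoxymethyl)-3-methyl-3-(4-methylpent-3-en-1-yl)dihydrofuran-2(3H)-one
Product: 10 (3R,4S)-4-(dimethoxymethyl)-3-methyl-3-(4-methylpent-3-en-1-yl)tetrahydrofuran-2-ol (anomer mixture)
Conditions: i-Bu2AlH (1.2 equiv), CH2Cl2, −78 °C; aq. potassium sodium tartrate
Reagents that add atoms: none
Why: Partial hydride reduction of a γ-lactone should stop at the aluminium hemiacetal at low temperature, and the α-quaternary centre cannot epimerise.

Step 7
Reactants: 10 (3R,4S)-4-(dimethoxymethyl)-3-methyl-3-(4-methylpent-3-en-1-yl)tetrahydrofuran-2-ol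
Product: 11 (2S,3R)-2-(dimethoxymethyl)-3-ethynyl-3,7-dimethyloct-6-en-1-ol
Conditions: dimethyl (1-diazo-2-oxopropyl)phosphonate, K2CO3, MeOH, 0 → 40 °C
Reagents that add atoms: dimethyl (1-diazo-2-oxopropyl)phosphonate, CC(=O)C(=[N+]=[N-])P(=O)(OC)OC
Why: Ohira–Bestmann homologation should act on the open hydroxy-aldehyde form of the lactol, whose formyl carbon (C3) sits on a quaternary centre and so cannot epimerise, and it releases the C5 arm as a primary alcohol.

Step 8
Reactants: 11 (2S,3R)-2-(dimethoxymethyl)-3-ethynyl-3,7-dimethyloct-6-en-1-ol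
Product: 13 (4R,5S)-5-(dimethoxymethyl)-4-methyl-4-(4-methylpent-3-en-1-yl)-6-(triethylsilyloxy)hex-2-yn-1-ol, via triethylsilyl ether 12 (not isolated)
Conditions: n-BuLi (1.05 equiv), THF, −78 → 0 °C; Et3SiCl (1.05 equiv), 0 °C; then n-BuLi (1.1 equiv), −78 °C; (CH2O)n, −78 °C → rt
Reagents that add atoms: chlorotriethylsilane, CC[Si](Cl)(CC)CC; paraformaldehyde (as formaldehyde), C=O
Why: O-silylation of the lithium alkoxide, then acetylide formation and addition to formaldehyde in one flask, should mark the arm oxygen with an acid-labile group and leave the new propargylic hydroxyl free to direct step 9.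

Step 9
Reactants: 13 (4R,5S)-5-(dimethoxymethyl)-4-methyl-4-(4-methylpent-3-en-1-yl)-6-(triethylsilyloxy)hex-2-yn-1-ol
Product: 15 (2Z,4R,5S)-5-(dimethoxymethyl)-2-iodo-4-methyl-4-(4-methylpent-3-en-1-yl)-6-(triethylsilyloxy)hex-2-en-1-ol, via alkenylstannane 14 (not isolated)
Conditions: Bu3SnH (1.2 equiv), [(C5Me5)RuCl]4 (2.5 mol %), CH2Cl2, rt; then I2, CH2Cl2, 0 °C; aq. Na2S2O3
Reagents that add atoms: tributylstannane, CCCC[SnH](CCCC)CCCC (tin of 14); iodine, II
Why: Hydroxyl-directed ruthenium-catalysed trans-hydrostannation should place tin on the carbinol-side carbon with hydrogen trans to it, and iododestannylation proceeds with retention, so the halogen ends cis to the quaternary carbon, which later makes the C1 carbonyl cis to C4; the non-radical pathway spares the homoprenyl alkene.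

Step 10
Reactants: 15 (2Z,4R,5S)-5-(dimethoxymethyl)-2-iodo-4-methyl-4-(4-methylpent-3-en-1-yl)-6-(triethylsilyloxy)hex-2-en-1-ol
Product: 16 tert-butyldiphenylsilyl ether of 15 (Z-iodoalkene and both stereocentres unchanged)
Conditions: t-BuPh2SiCl, imidazole, CH2Cl2, rt
Reagents that add atoms: tert-butyl(chloro)diphenylsilane, CC(C)(C)[Si](Cl)(c1ccccc1)c1ccccc1
Why: Silylation of the primary allylic alcohol with a group chosen to outlast the aqueous acid that later removes the triethylsilyl ether and the acetal.

Step 11
Reactants: 16 tert-butyldiphenylsilyl ether of 15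
Product: 17 (Z)-2-[(tert-butyldiphenylsilyloxy)methyl]-5-(dimethoxymethyl)-4-methyl-4-(4-methylpent-3-en-1-yl)-6-(triethylsilyloxy)hex-2-enal (formyl cis to the quaternary carbon; stereocentres as in 11)
Conditions: t-BuLi (2.1 equiv), Et2O, −78 °C; DMF, −78 → 0 °C; aq. NH4Cl
Reagents that add atoms: N,N-dimethylformamide, CN(C)C=O
Why: Iodine–lithium exchange and formylation of the alkenyllithium both occur with retention of alkene geometry, and the Z-enal should not isomerise because it already has the flat formyl group, not the silyloxymethyl group, beside the quaternary carbon.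

Step 12
Reactants: 17 the Z-enal; 18 allyl acetate
Product: 19 allyl (4Z)-4-[(tert-butyldiphenylsilyloxy)methyl]-6-[1,1-dimethoxy-3-(triethylsilyloxy)propan-2-yl]-3-hydroxy-6,10-dimethylundeca-4,9-dienoate (C3 carbinol epimers; other centres as in 11)
Conditions: LiN(i-Pr)2, 18, THF, −78 °C; then 17, −78 °C; aq. NH4Cl
Reagents that add atoms: none
Why: Aldol 1,2-addition of the lithium enolate of allyl acetate to the enal brings in C7 and the allyl ester, and the unselective new carbinol centre (C1) does not matter because it is oxidised in step 15.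

Step 13
Reactants: 19 the β-hydroxy allyl ester
Product: 20 allyl (4Z)-4-[(tert-butyldiphenylsilyloxy)methyl]-3-hydroxy-6-(1-hydroxy-3-oxopropan-2-yl)-6,10-dimethylundeca-4,9-dienoate (used crude)
Conditions: p-TsOH·H2O (cat.), acetone/H2O (10:1), rt → 40 °C
Reagents that add atoms: water, O
Why: Acid hydrolysis should cleave the triethylsilyl ether and the dimethyl acetal while the tert-butyldiphenylsilyl ether and the allyl ester persist, unveiling the C6 aldehyde and the arm hydroxyl together.

Step 14
Reactants: 20 the hydroxy aldehyde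
Product: 22 allyl (4Z)-4-[(tert-butyldiphenylsilyloxy)methyl]-3-hydroxy-6,10-dimethyl-6-(6-oxo-3,6-dihydro-2H-pyran-3-yl)undeca-4,9-dienoate, via hydroxy enoate 21 (not isolated)
Conditions: (PhO)2P(O)CH2CO2Et, NaI, DBU, THF, −78 → 0 °C; then p-TsOH (cat.), toluene, rt
Reagents that add atoms: ethyl 2-(diphenoxyphosphoryl)acetate, CCOC(=O)CP(=O)(Oc1ccccc1)Oc1ccccc1
Why: Z-selective Horner–Wadsworth–Emmons olefination with a diaryl phosphonoacetate under amine/NaI conditions tolerates the free hydroxyls, and only the Z-δ-hydroxy enoate can lactonise to the 5,6-dihydropyran-2-one; C1 is deliberately still a carbinol so that no β-keto ester enolate can attack the C6 aldehyde.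

Step 15
Reactants: 22 the hydroxy dihydropyranone
Product: 23 allyl (4Z)-4-[(tert-butyldiphenylsilyloxy)methyl]-6,10-dimethyl-3-oxo-6-(6-oxo-3,6-dihydro-2H-pyran-3-yl)undeca-4,9-dienoate (C1 ketone cis to C4 across C2=C3; C4 and C5 as set in steps 5 and 1)
Conditions: Dess–Martin periodinane, NaHCO3, CH2Cl2, 0 °C → rt
Reagents that add atoms: none
Why: Dess–Martin oxidation of the allylic β-hydroxy ester should give the β-keto ester under buffered, non-basic conditions that leave the unsaturated lactone and its γ-stereocentre C5 alone.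

Step 16
Reactants: 23 the Z-enone β-keto allyl ester
Product: 24 cis-fused cycloheptenone δ-lactone (allyl ester on C7; C1 ketone; silyloxymethyl on C2; C2=C3; quaternary C4; lactone C5–CH2–O–C(=O)–CH2–C6; H on C5 and C6 cis; C7 epimers and enol)
Conditions: Cs2CO3 (0.3 equiv), MeCN (0.01 M), 0 °C → rt
Reagents that add atoms: none
Why: Cs2CO3 removes the doubly activated C7 proton, the cesium enolate adds to C6, the β-carbon of the unsaturated δ-lactone, and the lactone enolate so formed is reprotonated by further β-keto ester, so the base is catalytic. This is an intramolecular Michael addition of a β-keto ester to an unsaturated ester, a known reaction type whose seven-membered version is the less common one. The ring C1–C7 closes in the 7-exo-trig mode by forming C6–C7, with the enoate α-carbon left outside the new ring. The one new stereocentre that matters, C6, is controlled by the tether: the nucleophile hangs from C4 on C5 and can reach C6 only along the axial trajectory on the lactone face that carries the C5–C4 bond, which should give the cis-fused bicycle with the future acetonyl carbon cis to the C5 arm, whereas C7 forms as a mixture and is erased in step 21. The step needs C-attack of C7 at C6 in preference to γ-deprotonation of the lactone at C5, attack at C3 and intermolecular addition; these are secured by the acidity gap between the β-keto ester and the lactone γ-hydrogen under carbonate, by C2 being sp2 and C4 quaternary (no second enolisable site), by the neopentyl shielding of C3 and by high dilution. The Z-alkene C2=C3 and the gem-disubstituted C4 hold C7 and C6 within bonding distance.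

Step 17
Reactants: 24 the cis-fused lactone
Product: 25 allyl 3-[(tert-butyldiphenylsilyloxy)methyl]-6-(hydroxymethyl)-7-{2-[methoxy(methyl)amino]-2-oxoethyl}-5-methyl-5-(4-methylpent-3-en-1-yl)-2-oxocyclohept-3-ene-1-carboxylate (used crude)
Conditions: MeNH(OMe)·HCl, i-PrMgCl, THF, −20 → 0 °C; aq. NH4Cl
Reagents that add atoms: N,O-dimethylhydroxylamine hydrochloride, CNOC.Cl
Why: Aminolysis of the lactone by the magnesium amide gives the Weinreb amide and frees the C5 arm as a primary alcohol, while the first equivalent of base turns the β-keto ester into a magnesium enolate that shields the C1 ketone and the allyl ester.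

Step 18
Reactants: 25 the hydroxy Weinreb amide
Product: 26 the corresponding C5 aldehyde (6-formyl analogue of 25)
Conditions: Dess–Martin periodinane, NaHCO3, CH2Cl2, 0 °C
Reagents that add atoms: none
Why: Buffered Dess–Martin oxidation of the primary alcohol, run directly on crude 25, should pre-empt relactonisation and keep epimerisation of the new α-stereocentre C5 to a minimum.

Step 19
Reactants: 26 the C5 aldehyde
Product: 27 the C5 alkyne (6-ethynyl analogue of 25)
Conditions: dimethyl (1-diazo-2-oxopropyl)phosphonate, K2CO3, allyl alcohol/THF, 0 °C → rt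
Reagents that add atoms: dimethyl (1-diazo-2-oxopropyl)phosphonate, CC(=O)C(=[N+]=[N-])P(=O)(OC)OC
Why: Ohira–Bestmann homologation is selective for the aldehyde; the β-keto ester rests as its potassium enolate, allyl alcohol as the protic component makes any ester exchange degenerate, and the amide side chain, unlike a methyl ketone, cannot undergo aldol addition to the aldehyde.

Step 20
Reactants: 27 the alkynyl Weinreb amide
Product: 28 allyl 3-[(tert-butyldiphenylsilyloxy)methyl]-6-ethynyl-5-methyl-5-(4-methylpent-3-en-1-yl)-2-oxo-7-(2-oxopropyl)cyclohept-3-ene-1-carboxylate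
Conditions: MeMgBr (5 equiv), THF, −20 → 0 °C; aq. NH4Cl
Reagents that add atoms: methylmagnesium bromide, C[Mg]Br
Why: Grignard addition to the Weinreb amide stops at the chelated tetrahedral intermediate and gives the acetonyl ketone on work-up, the first equivalents having converted the β-keto ester into a magnesium enolate that protects the C1 ketone and the ester.

Step 21
Reactants: 28 the β-keto allyl ester
Product: 29 2-[(tert-butyldiphenylsilyloxy)methyl]-5-ethynyl-4-methyl-4-(4-methylpent-3-en-1-yl)-6-(2-oxopropyl)cyclohept-2-en-1-one (C4, C5 and C6 as in the target)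
Conditions: Pd(PPh3)4 (5 mol %), morpholine, THF, rt
Reagents that add atoms: none
Why: Tsuji–Trost-type deallylation by zerovalent palladium with morpholine as allyl acceptor, followed by spontaneous decarboxylation of the β-keto acid, removes the activating group at C7 under near-neutral conditions that should not provoke aldol reaction between the two ketones or retro-Michael cleavage at C6.

Step 22
Reactants: 29 the alkynyl diketone; 30 3-methylbut-2-enoic acid
Product: 31 tert-butyldiphenylsilyl ether of the target (Z-enol ester)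
Conditions: Ru(C4H7)2(Ph2P(CH2)4PPh2) (5 mol %), toluene, 65 °C
Reagents that add atoms: none
Why: Ruthenium-catalysed anti-Markovnikov addition of a carboxylic acid to a terminal alkyne via a ruthenium vinylidene should deliver the carboxylate to the terminal carbon and give the Z-enol ester, the bulky substituent on the alkyne favouring terminal attack.

Step 23
Reactants: 31 the silyl-protected target
Product: 32 (Z)-2-[(1R,2R,7S)-4-(hydroxymethyl)-2-methyl-2-(4-methylpent-3-en-1-yl)-5-oxo-7-(2-oxopropyl)cyclohept-3-en-1-yl]ethenyl 3-methylbut-2-enoate (CNP0415257.1)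
Conditions: HF·pyridine, pyridine, THF, 0 °C → rt
Reagents that add atoms: none
Why: Desilylation with buffered HF should free the C2 hydroxymethyl group without cleaving the enol ester or triggering base-mediated aldol chemistry of the 1,5-diketone.

**Compound list**

1 | furan-2(5H)-one | O=C1OCC=C1 | starting material
2 | potassium vinyltrifluoroborate | [K+].C=C[B-](F)(F)F | starting material
3 | (R)-4-vinyldihydrofuran-2(3H)-one | O=C1C[C@H](C=C)CO1 | intermediate
4 | (S)-5-oxotetrahydrofuran-3-carbaldehyde | O=C1C[C@H](C=O)CO1 | intermediate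
5 | (S)-4-(dimethoxymethyl)dihydrofuran-2(3H)-one | O=C1C[C@H](C(OC)OC)CO1 | intermediate
6 | 5-bromo-2-methylpent-2-ene | CC(C)=CCCBr | starting material
7 | 5-iodo-2-methylpent-2-ene | CC(C)=CCCI | intermediate
8 | (3S,4S)-4-(dimethoxymethyl)-3-(4-methylpent-3-en-1-yl)dihydrofuran-2(3H)-one | O=C1[C@@H](CCC=C(C)C)[C@H](C(OC)OC)CO1 | intermediate
9 | (3R,4S)-4-(dimethoxymethyl)-3-methyl-3-(4-methylpent-3-en-1-yl)dihydrofuran-2(3H)-one | O=C1[C@](C)(CCC=C(C)C)[C@H](C(OC)OC)CO1 | intermediate
10 | (3R,4S)-4-(dimethoxymethyl)-3-methyl-3-(4-methylpent-3-en-1-yl)tetrahydrofuran-2-ol, anomer mixture | OC1[C@](C)(CCC=C(C)C)[C@H](C(OC)OC)CO1 | intermediate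
11 | (2S,3R)-2-(dimethoxymethyl)-3-ethynyl-3,7-dimethyloct-6-en-1-ol | C#C[C@](C)(CCC=C(C)C)[C@H](C(OC)OC)CO | intermediate
12 | triethylsilyl ether of 11 | C#C[C@](C)(CCC=C(C)C)[C@H](C(OC)OC)CO[Si](CC)(CC)CC | intermediate
13 | (4R,5S)-5-(dimethoxymethyl)-4-methyl-4-(4-methylpent-3-en-1-yl)-6-(triethylsilyloxy)hex-2-yn-1-ol | OCC#C[C@](C)(CCC=C(C)C)[C@H](C(OC)OC)CO[Si](CC)(CC)CC | intermediate
14 | (Z)-2-(tributylstannyl) analogue of 15 (tin cis to the quaternary carbon) | OC/C([Sn](CCCC)(CCCC)CCCC)=C/[C@](C)(CCC=C(C)C)[C@H](C(OC)OC)CO[Si](CC)(CC)CC | intermediate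
15 | (2Z,4R,5S)-5-(dimethoxymethyl)-2-iodo-4-methyl-4-(4-methylpent-3-en-1-yl)-6-(triethylsilyloxy)hex-2-en-1-ol | OC/C(I)=C/[C@](C)(CCC=C(C)C)[C@H](C(OC)OC)CO[Si](CC)(CC)CC | intermediate
16 | tert-butyldiphenylsilyl ether of 15 | CC(C)(C)[Si](c1ccccc1)(c1ccccc1)OC/C(I)=C/[C@](C)(CCC=C(C)C)[C@H](C(OC)OC)CO[Si](CC)(CC)CC | intermediate
17 | (Z)-2-[(tert-butyldiphenylsilyloxy)methyl]-5-(dimethoxymethyl)-4-methyl-4-(4-methylpent-3-en-1-yl)-6-(triethylsilyloxy)hex-2-enal | O=C/C(CO[Si](c1ccccc1)(c1ccccc1)C(C)(C)C)=C\[C@](C)(CCC=C(C)C)[C@H](C(OC)OC)CO[Si](CC)(CC)CC | intermediate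
18 | allyl acetate | CC(=O)OCC=C | starting material
19 | allyl (4Z)-4-[(tert-butyldiphenylsilyloxy)methyl]-6-[1,1-dimethoxy-3-(triethylsilyloxy)propan-2-yl]-3-hydroxy-6,10-dimethylundeca-4,9-dienoate, C3 epimers | C=CCOC(=O)CC(O)/C(CO[Si](c1ccccc1)(c1ccccc1)C(C)(C)C)=C\[C@](C)(CCC=C(C)C)[C@H](C(OC)OC)CO[Si](CC)(CC)CC | intermediate
20 | allyl (4Z)-4-[(tert-butyldiphenylsilyloxy)methyl]-3-hydroxy-6-(1-hydroxy-3-oxopropan-2-yl)-6,10-dimethylundeca-4,9-dienoate | C=CCOC(=O)CC(O)/C(CO[Si](c1ccccc1)(c1ccccc1)C(C)(C)C)=C\[C@](C)(CCC=C(C)C)[C@H](C=O)CO | intermediate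
21 | Z-hydroxy enoate from 20 (ethyl (Z)-enoate on C6, free arm hydroxyl) | C=CCOC(=O)CC(O)/C(CO[Si](c1ccccc1)(c1ccccc1)C(C)(C)C)=C\[C@](C)(CCC=C(C)C)[C@H](/C=C\C(=O)OCC)CO | intermediate
22 | allyl (4Z)-4-[(tert-butyldiphenylsilyloxy)methyl]-3-hydroxy-6,10-dimethyl-6-(6-oxo-3,6-dihydro-2H-pyran-3-yl)undeca-4,9-dienoate | C=CCOC(=O)CC(O)/C(CO[Si](c2ccccc2)(c2ccccc2)C(C)(C)C)=C\[C@](C)(CCC=C(C)C)[C@H]1COC(=O)C=C1 | intermediate
23 | allyl (4Z)-4-[(tert-butyldiphenylsilyloxy)methyl]-6,10-dimethyl-3-oxo-6-(6-oxo-3,6-dihydro-2H-pyran-3-yl)undeca-4,9-dienoate (key-step precursor) | C=CCOC(=O)CC(=O)/C(CO[Si](c2ccccc2)(c2ccccc2)C(C)(C)C)=C\[C@](C)(CCC=C(C)C)[C@H]1COC(=O)C=C1 | intermediate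
24 | cis-fused cycloheptenone δ-lactone with allyl ester on C7 (key-step product) | C=CCOC(=O)C1C(=O)C(CO[Si](c3ccccc3)(c3ccccc3)C(C)(C)C)=C[C@](C)(CCC=C(C)C)[C@H]2COC(=O)C[C@@H]12 | intermediate
25 | allyl 3-[(tert-butyldiphenylsilyloxy)methyl]-6-(hydroxymethyl)-7-{2-[methoxy(methyl)amino]-2-oxoethyl}-5-methyl-5-(4-methylpent-3-en-1-yl)-2-oxocyclohept-3-ene-1-carboxylate | C=CCOC(=O)C1C(=O)C(CO[Si](c3ccccc3)(c3ccccc3)C(C)(C)C)=C[C@](C)(CCC=C(C)C)[C@@H](CO)[C@H]1CC(=O)N(C)OC | intermediate
26 | 6-formyl analogue of 25 | C=CCOC(=O)C1C(=O)C(CO[Si](c3ccccc3)(c3ccccc3)C(C)(C)C)=C[C@](C)(CCC=C(C)C)[C@@H](C=O)[C@H]1CC(=O)N(C)OC | intermediate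
27 | 6-ethynyl analogue of 25 | C=CCOC(=O)C1C(=O)C(CO[Si](c3ccccc3)(c3ccccc3)C(C)(C)C)=C[C@](C)(CCC=C(C)C)[C@@H](C#C)[C@H]1CC(=O)N(C)OC | intermediate
28 | allyl 3-[(tert-butyldiphenylsilyloxy)methyl]-6-ethynyl-5-methyl-5-(4-methylpent-3-en-1-yl)-2-oxo-7-(2-oxopropyl)cyclohept-3-ene-1-carboxylate | C=CCOC(=O)C1C(=O)C(CO[Si](c3ccccc3)(c3ccccc3)C(C)(C)C)=C[C@](C)(CCC=C(C)C)[C@@H](C#C)[C@H]1CC(C)=O | intermediate
29 | 2-[(tert-butyldiphenylsilyloxy)methyl]-5-ethynyl-4-methyl-4-(4-methylpent-3-en-1-yl)-6-(2-oxopropyl)cyclohept-2-en-1-one | CC(=O)C[C@H]1CC(=O)C(CO[Si](c3ccccc3)(c3ccccc3)C(C)(C)C)=C[C@](C)(CCC=C(C)C)[C@H]1C#C | intermediate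
30 | 3-methylbut-2-enoic acid | CC(C)=CC(=O)O | starting material
31 | tert-butyldiphenylsilyl ether of the target | CC(=O)C[C@H]1CC(=O)C(CO[Si](c3ccccc3)(c3ccccc3)C(C)(C)C)=C[C@](C)(CCC=C(C)C)[C@H]1/C=C\OC(=O)C=C(C)C | intermediate
32 | (Z)-2-[(1R,2R,7S)-4-(hydroxymethyl)-2-methyl-2-(4-methylpent-3-en-1-yl)-5-oxo-7-(2-oxopropyl)cyclohept-3-en-1-yl]ethenyl 3-methylbut-2-enoate | CC(=O)C[C@H]1CC(=O)C(CO)=C[C@](C)(CCC=C(C)C)[C@H]1/C=C\OC(=O)C=C(C)C | target

**Step count and risks**

Total step count: 23. Longest linear sequence: 22 steps (steps 1, 2 and 4–23 from furan-2(5H)-one); step 3 is a side branch.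

The three steps most likely to fail:

1. Step 16 (key ring closure). The cesium enolate may not reach C6 through the twisted Z-enone, the addition may be reversible, or the lactone may be deprotonated at C5 with loss of configuration or double-bond migration; oligomerisation by intermolecular addition is also possible. Fallback: a Lewis-acid-mediated Mukaiyama–Michael closure in place of the anionic one. It sets out from 23, which is converted with Me3SiCl/Et3N into the trimethylsilyl enol ether of the β-keto ester F1. F1 is then treated with TiCl4 in CH2Cl2 at −78 °C, so that the lactone carbonyl is activated and the silyl enol ether carbon C7 attacks C6 under the same tether control. No free base is present, so γ-deprotonation is avoided, and the adduct is held as a metal ketene acetal until aqueous work-up, so the closure cannot revert. The fallback comes back to the route at 24.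

2. Step 14 (olefination of the unprotected β-hydroxy aldehyde and lactonisation). Under the amine base the aldehyde may epimerise at C5 or lose water before the hindered formyl group is olefinated, and incomplete Z-selectivity would leave material that cannot lactonise. Fallback: tether the phosphonate and close the lactone by intramolecular olefination. It sets out from 19: PPTS in MeOH at 0 °C removes only the triethylsilyl group to give the diol acetal F2. The primary arm hydroxyl of F2 is acylated selectively with diethylphosphonoacetic acid (EDC·HCl, DMAP, 0 °C) to give the phosphonoacetate F3. Acetal hydrolysis (p-TsOH, acetone/H2O) then gives the aldehyde phosphonoacetate F4, and intramolecular Horner–Wadsworth–Emmons reaction (LiCl, i-Pr2NEt, MeCN) closes the unsaturated lactone with the geometry fixed by the ring. The fallback comes back to the route at 22.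

3. Step 9 (trans-hydrostannation/iodination). The alkyne carries a quaternary carbon and tin must end cis to it, so the hydrometalation may stall or lose regiocontrol, and the iodination may be accompanied by reaction at the trisubstituted alkene. Fallback: replace the stereodefined hydrometalation by a geometry-independent diol that is then differentiated by sterics. It sets out from 13: titanium-catalysed hydromagnesiation (i-BuMgCl, (C5H5)2TiCl2 cat., Et2O) places magnesium on the carbinol-side carbon, and quenching with formaldehyde gives the 2-alkylidene-propane-1,3-diol F5, in which the two hydroxymethyl groups differ only in being cis or trans to the quaternary carbon. Mono-silylation with t-BuPh2SiCl/imidazole at −20 °C should take the less hindered hydroxymethyl group, trans to the quaternary carbon, giving the mono-silyl ether F6. Oxidation of the remaining hydroxymethyl group, cis to the quaternary carbon, with MnO2 or Dess–Martin periodinane then gives the Z-enal. The fallback comes back to the route at 17.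

**Further compounds**

F1 | step 16 | trimethylsilyl enol ether of β-keto ester 23 | C=CCOC(=O)C=C(O[Si](C)(C)C)/C(CO[Si](c2ccccc2)(c2ccccc2)C(C)(C)C)=C\[C@](C)(CCC=C(C)C)[C@H]1COC(=O)C=C1
F2 | step 14 | diol acetal (19 without the triethylsilyl group) | C=CCOC(=O)CC(O)/C(CO[Si](c1ccccc1)(c1ccccc1)C(C)(C)C)=C\[C@](C)(CCC=C(C)C)[C@H](C(OC)OC)CO
F3 | step 14 | diethylphosphonoacetate of the arm hydroxyl of F2 | C=CCOC(=O)CC(O)/C(CO[Si](c1ccccc1)(c1ccccc1)C(C)(C)C)=C\[C@](C)(CCC=C(C)C)[C@H](C(OC)OC)COC(=O)CP(=O)(OCC)OCC
F4 | step 14 | aldehyde phosphonoacetate from F3 | C=CCOC(=O)CC(O)/C(CO[Si](c1ccccc1)(c1ccccc1)C(C)(C)C)=C\[C@](C)(CCC=C(C)C)[C@H](C=O)COC(=O)CP(=O)(OCC)OCC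
F5 | step 9 | 2-alkylidene-propane-1,3-diol from 13 | OCC(CO)=C[C@](C)(CCC=C(C)C)[C@H](C(OC)OC)CO[Si](CC)(CC)CC
F6 | step 9 | mono-tert-butyldiphenylsilyl ether of F5 (free hydroxymethyl cis to the quaternary carbon) | OC/C(CO[Si](c1ccccc1)(c1ccccc1)C(C)(C)C)=C\[C@](C)(CCC=C(C)C)[C@H](C(OC)OC)CO[Si](CC)(CC)CC
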